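By 120 s the alpha run had lost 16.2% of its J but showed 9.0% of G. The difference sat in a pool between them. I took that pool as the concentration that sets the rate of G.

| flask | J | L | Z | D | remark | time |
|---|---|---|---|---|---|---|
| alpha | 36 mM | 1.2 equiv | 12 mol% | 8 mol% | run made earlier |  |
| delta | 36 mM | 1.2 equiv | 12 mol% | 9.3 mol% | run made earlier |  |
| beta | 36 mM | 0.54 equiv | 12 mol% | 10 mol% | run made earlier |  |
| Thursday's | 36 mM | 1.20 equiv | 12 mol% | 10 mol% |  | 4.0 min |
| Wednesday's | 36 mM | 0.400 equiv | 12 mol% | 15 mol% |  | 4.0 min |

- alpha (time / s: G / %, J / %): 15.0: 0, 97.5; 40.0: 1.6, 93.6; 80.0: 4.6, 88.9; 120: 9.0, 83.8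
- delta (time / s: G / %, J / %): 15.0: 0, 97.1; 40.0: 1.8, 93.8; 80.0: 5.7, 89.3; 120: 9.5, 84.4
- beta (time / s: G / %, J / %): 30.0: 0.5, 95.1; 60.0: 2.3, 91.7; 90.0: 4.0, 88.2; 120: 5.9, 84.6

(each reading ± 0.3 percentage points)



- which of the two ends with the higher amount of G, in percent of the J charged ("neither" if they lie within 2 percentage points) (Thursday's / Wednesday's / neither)
- G at the end, in percent of the J charged, Thursday's
- G at the end, in percent of the J charged, Wednesday's

I read the alpha run between 80.0 s and 120 s:

pool = 6.85%

rise of G, as a fraction of the J charged = 0.0660 min⁻¹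

rise over pool = 0.964 min⁻¹

This drain constant is the share of the pool that becomes G each minute, a pseudo-first-order constant while L and D barely change. I assumed it follows the product of the charges of L and D.

That needed a test, so I tried the beta run:

scaled from alpha = 0.542 min⁻¹

read from beta = 0.439 min⁻¹

The gap worried me. But that reading rests on a rise of 1.9 percentage points between two readings, each with a scatter of 0.3 points. I kept the rule.

J left at about 0.0783 min⁻¹ of its charge in the alpha run. If the pool passes on what it receives, it stands at feed over drain. Taken as a constant share of the J remaining, the loss by 4.0 min is 29.3%.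

Thursday's: drain 1.20 min⁻¹, pool 6.50%, G 22.8%

Wednesday's: drain 0.602 min⁻¹, pool 13.0%, G 16.3%

I doubted Wednesday's figure twice. Its pool had reached 91.0% of that level, which raises G. But that G would take 40.6% of its L, which slows the drain and lowers G. The two pulled against each other, so I kept my figure.

The forecast named Thursday's, with 24% and 12%, calling Thursday's rate “capped by J supply”. Its Wednesday figure lay 4.3 points below mine.

The flask gave the higher G on Thursday's: 22.1% on Thursday's and 14.6% on Wednesday's.

    J + Z ⇌ Z + X (K = 0.340, k = 0.400 M⁻¹ s⁻¹)
    L + D + X → D + G (k = 120 M⁻² s⁻¹)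

The pool is X. On Wednesday's flask X was made 1.55 times as fast as it was used at 1.58 min and 1.13 times at 4.00 min, each step taken net, and it stood at 10.9% at 4.00 min, while Thursday's flask held 6.27% at 2.00 min and 6.23% at 4.00 min. Over the second half, taking L and X as the means of their values at its two ends, the drain constant read from the alpha run gives a rise of G of 0.0449 min⁻¹ on Wednesday's flask against an average of 0.0422 min⁻¹, and 0.0653 min⁻¹ on Thursday's flask against 0.0613 min⁻¹.

The earlier runs and the new flask were computed with made-up constants.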